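## The problem

Target 25 is the 3-O-(3-hydroxy-4,5-dimethoxybenzoyl) ester of a 2,3-cis flavan-3-ol. It is a 3,4-dihydro-2H-chromene whose pyran ring C is fused to the 5,7-dihydroxylated ring A through O1–C8a and C4–C4a, with the catechol ring B on C2 and the aroyloxy group on C3. There are two stereocentres, C2 and C3, both R and cis to each other. C2 is a benzylic ether carbon and can be made first as a resolvable furyl carbinol. Once fixed it can control C3, because a hydride delivered to a C3 carbonyl from the face away from ring B gives the cis alcohol. The same C2 is the weak point of every flavan: with the electron-rich ring A on O1 and the para-oxygenated ring B on C2, the O1–C2 bond opens under acid (benzylic cation) or base (quinone methide), which scrambles C2, and the free polyphenol is easily oxidised. The ester must be carried without strong nucleophiles, and the five phenols that end free need masks that leave under neutral conditions while two methyl ethers stay. The feature that opens the route is the substitution of ring A: oxygen on C8a, C5 and C7, carbon on C4a, hydrogen on C6 and C8. This is the pattern written by a vinylketene whose alkene is the O1–C8a=C4a enol ether of a dihydropyran and a siloxyacetylene that supplies C6 and C7, so ring A can be grown last on a simple pyran that already holds C2, C3 and the ester.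

## Retrosynthesis

**25 from 23 through 24.** No skeletal bond is cut. The three benzyl ethers (ring B and the benzoate) and the silyl ether on O7 are put back. Groups removed by fluoride and by neutral hydrogenolysis keep the polyphenol out of the synthesis until its last two operations. Selective cleavage of methyl ethers, the neighbouring option, is impossible beside the two methoxy groups that must stay. The forward steps must spare the C3 ester, the benzylic O1–C2 bond and both stereocentres.

**23 from 18 and 19.** Four bonds of ring A are cut: C8–C8a, C7–C8, C5–C6 and C4a–C5. What remains is diazo ketone 18, a monocyclic dihydropyran that already carries C2, C3 and the ester, and the two-carbon ynol ether 19. The neighbouring cuts keep ring A and break ring C instead (O1–C8a, C4–C4a, or O1–C2 together with C3–C4). Each of those forms or handles C2 while the electron-rich arene is attached to it, which is the situation in which C2 scrambles. Cutting ring A turns a tricycle into a one-ring precursor, and the oxygen pattern then follows from mechanism and not from directing effects. The forward reaction has to generate vinylketene 20 by Wolff rearrangement, combine it with 19 in one regiochemical sense to cyclobutenone 21, and carry 21 through dienylketene 22 to the phenol without acid or base.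

**18 from 13 through 16 and 14.** The carbon–nitrogen bond of the diazo group is removed first. 18 goes back to methyl ketone 16, with diazo transfer onto the methyl group after activation as trifluoroacetyl diketone 17. The alternative, acylating diazomethane with an acid chloride, risks dipolar addition to the conjugated double bond. Next the bond from pyran C6 (the future C8a) to the acetyl carbon is cut: 16 comes from ketene acetal phosphate 14 and an acetyl anion equivalent by cross-coupling, through ethoxyvinyl diene 15. Phosphate 14 is the enol derivative of lactone 13, so the sp2 carbon C8a, its oxygen O1 and the C4a–H lost in the final tautomerisation all come from an ordinary δ-lactone. These steps use strong bases and must not touch the aroyl ester. The benzoate has no α-hydrogen, and enolisation is run at −78 °C with the electrophile present.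

**13 from 11 and 3 through 12.** The ester C–O bond is cut, and the saturated C4–C4a bond is traced back to the alkene of unsaturated ester 12, hence to allylic alcohol 11 and acid 3. Acylating 11 first and saturating afterwards is preferred to the reverse order, because a saturated δ-lactone with a free hydroxyl on the neighbouring carbon can slip into the five-membered lactone. Acid 3 is the benzyl ether of commercial acid 1 and is made through benzyl ester 2. The forward reactions are a mild esterification of a hindered secondary alcohol and an alkene hydrogenation that leaves benzyl ethers and an allylic ester alone.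

**11 from 8 through 10 and 9.** The C3–H bond is cut (hydride onto ketone 10), the lactone carbonyl is taken back to the lactol of 9, and 9 is the Achmatowicz product of furyl carbinol 8. One furan ring and the carbinol carbon thus deliver O1, C2, C3, C4, C4a and C8a with C2 already set. Building the same lactone from an open-chain dihydroxy acid would again favour the five-membered ring. The forward sequence has to oxidise the lactol without enolising the C2–H next to the ketone, and the hydride has to approach anti to the aryl group.

**8 from 4 and 5 through 7.** The bond between the furan and the carbinol carbon is cut. Lithiated furan 6 adds to aldehyde 5 to give racemic carbinol 7, and a kinetic resolution leaves 8. Both partners are commodity chemicals and the resolution of 2-furylcarbinols is dependable. The price is the loss of half of 7 at the second step, where material is cheapest.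

## Roads not taken

**Alternative 1:** The cut is C4–C4a. The precursor is an epoxy ether in which O1 of a benzyl-protected ring A already sits on the benzylic carbon C2 and C3–C4 is an oxirane. Activated by a Lewis acid or a strongly hydrogen-bonding solvent, the ortho carbon of ring A opens the epoxide at its CH2 terminus (6-endo). This closes ring C and frees the C3 hydroxyl in A1, 5,7,3',4'-tetra-O-benzyl-(−)-epicatechin. Esterification of A1 with 3 and one hydrogenolysis would finish the synthesis.
- Merits: ring A is bought, not built. Its two ortho positions are equivalent, so there is no regiochemical question on the arene. C3 keeps the configuration of the epoxide. The route is clearly shorter, probably by five or six steps.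
- Weak points: the precursor is an aryl ether of a para-oxygenated benzylic carbon, the arrangement that ionises. It must be made stereospecifically at a carbon that prefers SN1 and then survive the acid of the key step, so C2 is at risk twice. The internal epoxide carbon offers a competing 5-exo closure to a dihydrobenzofuran.
- Comparison: in step count and in the use of a ready-made ring A this road is better. The chosen plan sets against it that C2 and C3 are fixed on a pyran with no arene on O1 that never meets a Lewis acid, and that the oxygen pattern of ring A comes from mechanism.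

**Alternative 2:** The cut is O1–C8a. A syn 1,2-diol, from asymmetric dihydroxylation of an E-1,3-diarylpropene whose ring A carries an ortho bromine, is silylated on the homobenzylic hydroxyl. The free benzylic hydroxyl is then joined to the C–Br carbon by copper- or palladium-catalysed intramolecular O-arylation, giving silyl ether A2. Fluoride releases A1 for esterification with 3 and hydrogenolysis.
- Merits: both stereocentres come from one catalytic, predictable reaction and are carried with retention. That is better than the resolution of the chosen plan, which discards half of 7. Ring A is bought and every step has close precedent. The route is shorter by about four steps.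
- Weak points: two secondary hydroxyls must be told apart, otherwise the C3 hydroxyl closes a five-membered ring. The aryl bromide is electron-rich and flanked by two ortho substituents, the least favourable case for oxidative addition. A palladium benzylic alkoxide can undergo β-hydride elimination to the ketone with reduction of the C–Br bond. The protecting group on O3 costs two steps.
- Comparison: for this target this is probably the safer road, and it sets the stereochemistry more economically. The chosen plan answers only with three points: no hydroxyl differentiation and no hindered C–O coupling; a late, mechanism-controlled assembly of ring A, which would also give ring A analogues from one advanced intermediate; and a fragile flavan present only in the last three steps.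

**Alternative 3:** The cuts are O1–C2 and C3–C4. An ortho-quinone methide from a ring A salicyl alcohol would add across a Z-enol ester that carries ring B on one alkene carbon and the complete benzoate on the other. The oxa-Diels–Alder reaction closes ring C and gives the perbenzylated target A3 in one step, one hydrogenolysis from 25.
- Merits: the most convergent road. Two bonds, ring C and the ester come in a single operation, the cis relationship is read from the alkene geometry, and the total is perhaps five or six steps.
- Weak points: the dienophile is ambident. As an enol ester its nucleophilic carbon is the aryl-bearing one; as a styrene it is the acyloxy-bearing one. The required regiochemistry therefore rests on the aryl donor outweighing the acyloxy group. Enol esters are sluggish partners for a quinone methide that is stabilised by two alkoxy groups and dimerises readily. Above all, nothing controls absolute configuration and no established catalyst does so for this pairing, so the product would be racemic and a resolution would have to be added.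
- Comparison: in brevity and convergence this road is far superior. It is set aside only because the single enantiomer is required, which the chosen plan secures with established reactions.

Key step: step 12

Assumption: (triisopropylsilyloxy)acetylene 19 is a known, distillable silyl ynol ether and is entered as a purchased reagent.

## Steps

Step 1
Reactants: 1 3-hydroxy-4,5-dimethoxybenzoic acid
Product: 3 3-(benzyloxy)-4,5-dimethoxybenzoic acid, via benzyl ester 2 (not isolated)
Conditions: BnBr, K2CO3, DMF, 60 °C; then NaOH, MeOH/H2O, 60 °C; HCl to pH 2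
Reagents that add atoms: benzyl bromide, BrCc1ccccc1; sodium hydroxide, [Na+].[OH-]
Why: Williamson benzylation alkylates the phenol and the carboxylate, and saponification of the benzyl ester in the same pot returns the acid. The phenol stays masked as a benzyl ether that the final hydrogenolysis removes.

Step 2
Reactants: 4 furan; 5 3,4-bis(benzyloxy)benzaldehyde
Product: 7 rac-[3,4-bis(benzyloxy)phenyl](furan-2-yl)methanol, via 2-furyllithium 6 (not isolated)
Conditions: n-BuLi, THF, −78 to 0 °C; then 5, −78 °C to rt; H2O
Reagents that add atoms: none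
Why: C2 lithiation of furan and 1,2-addition of the heteroaryllithium to the non-enolisable aldehyde. The new stereocentre is formed racemic and is resolved in step 3.

Step 3
Reactants: 7 rac-[3,4-bis(benzyloxy)phenyl](furan-2-yl)methanol
Product: 8 (R)-[3,4-bis(benzyloxy)phenyl](furan-2-yl)methanol
Conditions: Ti(OiPr)4 (0.2 equiv), diisopropyl L-(+)-tartrate (0.24 equiv), t-BuOOH (0.6 equiv), 4 Å MS, CH2Cl2, −20 °C
Reagents that add atoms: none
Why: Sharpless kinetic resolution of a 2-furylcarbinol, in which the furan C2=C3 bond plays the part of the allylic alkene. With the L-(+)-tartrate the (S)-carbinol should be oxidised faster (to its pyranone), so (R)-8 is recovered enantioenriched at slightly over half conversion. This centre becomes C2 of the target.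

Step 4
Reactants: 8 (R)-[3,4-bis(benzyloxy)phenyl](furan-2-yl)methanol
Product: 9 (2R)-2-[3,4-bis(benzyloxy)phenyl]-6-hydroxy-2H-pyran-3(6H)-one (both C6 epimers)
Conditions: NBS, NaHCO3, NaOAc, THF/H2O (4:1), 0 °C
Reagents that add atoms: water, O
Why: Achmatowicz rearrangement. Bromonium attack on the furan, addition of water and ring opening give a cis-enedione that recloses through the carbinol oxygen. The carbinol carbon is not touched and keeps its configuration.

Step 5
Reactants: 9 (2R)-2-[3,4-bis(benzyloxy)phenyl]-6-hydroxy-2H-pyran-3(6H)-one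
Product: 10 (6R)-6-[3,4-bis(benzyloxy)phenyl]-2H-pyran-2,5(6H)-dione
Conditions: CrO3, H2SO4, acetone/H2O, 0 °C, short contact; crude product used at once
Reagents that add atoms: none
Why: Chromic acid oxidation of the allylic lactol to the lactone, the usual follow-up to an Achmatowicz product. Short contact at 0 °C and direct use of the crude dione limit enolisation at C6.

Step 6
Reactants: 10 (6R)-6-[3,4-bis(benzyloxy)phenyl]-2H-pyran-2,5(6H)-dione
Product: 11 (5R,6R)-6-[3,4-bis(benzyloxy)phenyl]-5-hydroxy-5,6-dihydro-2H-pyran-2-one
Conditions: NaBH4, CeCl3·7H2O, CH2Cl2/MeOH, −78 °C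
Reagents that add atoms: none
Why: Luche 1,2-reduction. Hydride adds to the C5 ketone of the nearly flat ring from the face opposite the C6 aryl group, which sets the new centre (C3 of the target) cis to the aryl group, as known for 6-substituted pyran-2,5-diones. CeCl3 suppresses conjugate reduction.

Step 7
Reactants: 11 (5R,6R)-6-[3,4-bis(benzyloxy)phenyl]-5-hydroxy-5,6-dihydro-2H-pyran-2-one; 3 3-(benzyloxy)-4,5-dimethoxybenzoic acid
Product: 12 (2R,3R)-2-[3,4-bis(benzyloxy)phenyl]-6-oxo-3,6-dihydro-2H-pyran-3-yl 3-(benzyloxy)-4,5-dimethoxybenzoate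
Conditions: EDC·HCl, DMAP (cat.), CH2Cl2, 0 °C to rt
Reagents that add atoms: none
Why: Steglich esterification of the secondary allylic alcohol. Acylating at this stage blocks translactonisation of the hydroxy lactone to the five-membered isomer, and no stereocentre is touched.

Step 8
Reactants: 12 (2R,3R)-2-[3,4-bis(benzyloxy)phenyl]-6-oxo-3,6-dihydro-2H-pyran-3-yl 3-(benzyloxy)-4,5-dimethoxybenzoate
Product: 13 (2R,3R)-2-[3,4-bis(benzyloxy)phenyl]-6-oxooxan-3-yl 3-(benzyloxy)-4,5-dimethoxybenzoate
Conditions: H2 (3 atm), RhCl(PPh3)3 (5 mol %), benzene/EtOH, rt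
Reagents that add atoms: none
Why: Homogeneous hydrogenation saturates the cis-disubstituted conjugated alkene. This catalyst does not hydrogenolyse benzyl ethers, the allylic ester or the benzylic C–O bond, and no hydride is present that could displace the allylic carboxylate.

Step 9
Reactants: 13 (2R,3R)-2-[3,4-bis(benzyloxy)phenyl]-6-oxooxan-3-yl 3-(benzyloxy)-4,5-dimethoxybenzoate
Product: 14 (2R,3R)-2-[3,4-bis(benzyloxy)phenyl]-6-[(diphenoxyphosphoryl)oxy]-3,4-dihydro-2H-pyran-3-yl 3-(benzyloxy)-4,5-dimethoxybenzoate
Conditions: KN(SiMe3)2 added to 13, (PhO)2P(O)Cl and HMPA, THF, −78 °C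
Reagents that add atoms: diphenyl chlorophosphate, O=P(Cl)(Oc1ccccc1)Oc1ccccc1
Why: Kinetic enolisation of the lactone at C5 of the oxanone ring (the future C4a; the benzoate has no α-hydrogen) with in situ O-phosphorylation gives the ketene acetal phosphate. It is a cross-coupling handle more stable than the corresponding triflate.

Step 10
Reactants: 14 (2R,3R)-2-[3,4-bis(benzyloxy)phenyl]-6-[(diphenoxyphosphoryl)oxy]-3,4-dihydro-2H-pyran-3-yl 3-(benzyloxy)-4,5-dimethoxybenzoate
Product: 16 (2R,3R)-6-acetyl-2-[3,4-bis(benzyloxy)phenyl]-3,4-dihydro-2H-pyran-3-yl 3-(benzyloxy)-4,5-dimethoxybenzoate, via ethoxyvinyl diene 15 (not isolated)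
Conditions: tributyl(1-ethoxyvinyl)stannane, Pd(PPh3)4 (10 mol %), LiCl, THF, 65 °C; then 0.5 M HCl, THF, 0 °C
Reagents that add atoms: tributyl(1-ethoxyvinyl)stannane, CCCC[Sn](CCCC)(CCCC)C(=C)OCC; water, O
Why: Stille coupling of the ketene acetal phosphate (oxidative addition into C–OP, chloride-assisted transmetalation, reductive elimination) gives diene 15. Dilute acid hydrolyses its acyclic enol ether selectively, because protonation at the terminal CH2 is fastest and the product is a deactivated 2-acyl enol ether.

Step 11
Reactants: 16 (2R,3R)-6-acetyl-2-[3,4-bis(benzyloxy)phenyl]-3,4-dihydro-2H-pyran-3-yl 3-(benzyloxy)-4,5-dimethoxybenzoate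
Product: 18 (2R,3R)-2-[3,4-bis(benzyloxy)phenyl]-6-(diazoacetyl)-3,4-dihydro-2H-pyran-3-yl 3-(benzyloxy)-4,5-dimethoxybenzoate, via trifluoroacetyl diketone 17 (not isolated)
Conditions: LiN(SiMe3)2, THF, −78 °C; CF3CO2CH2CF3; 5% HCl work-up; then MsN3, Et3N, H2O, MeCN, rt
Reagents that add atoms: methanesulfonyl azide, CS(=O)(=O)N=[N+]=[N-]; for intermediate 17 only: 2,2,2-trifluoroethyl trifluoroacetate, O=C(OCC(F)(F)F)C(F)(F)F
Why: Detrifluoroacetylative diazo transfer. Claisen trifluoroacetylation of the kinetic methyl enolate activates the methyl group for diazo transfer from the sulfonyl azide, and the trifluoroacetyl group leaves with the sulfonamide. Deprotonation at −78 °C at the methyl group avoids the γ-enolate that could expel the benzoate.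

Step 12
Reactants: 18 (2R,3R)-2-[3,4-bis(benzyloxy)phenyl]-6-(diazoacetyl)-3,4-dihydro-2H-pyran-3-yl 3-(benzyloxy)-4,5-dimethoxybenzoate; 19 (triisopropylsilyloxy)acetylene
Product: 23 (2R,3R)-2-[3,4-bis(benzyloxy)phenyl]-5-hydroxy-7-[(triisopropylsilyl)oxy]-3,4-dihydro-2H-chromen-3-yl 3-(benzyloxy)-4,5-dimethoxybenzoate, via vinylketene 20 (not isolated), via cyclobutenone 21 (not isolated), via dienylketene 22 (not isolated)
Conditions: hν (300 nm, Pyrex), 19 (3 equiv), ClCH2CH2Cl, rt; then 80 °C
Reagents that add atoms: none
Why: Light expels N2 from 18 and the pyranyl carbon C8a migrates to the carbene carbon (Wolff rearrangement, forming C8–C8a), so that ketene 20 is conjugated with the O1–C8a=C4a enol ether. The nucleophilic CH terminus of ynol ether 19 attacks the ketene carbonyl carbon and the siloxy-bearing carbon bonds to the ketene α-carbon, a polarity-matched [2+2] cycloaddition that gives 3-siloxycyclobutenone 21 (C5–C6 and C7–C8). On warming, 21 opens by reversible four-electron electrocyclic cleavage of its C5–C8 bond to dienylketene 22, and ring A is closed by thermal six-electron electrocyclisation of 22 at C4a–C5, the nucleophilic enol ether carbon meeting the ketene carbon, followed by enolisation to the phenol. The closest known reaction type is the Danheiser benzannulation in its photochemical Wolff form with siloxyalkynes, which is documented for diazo ketones whose migrating sp2 carbon bears a ring oxygen (2-furyl) and then gives 4-hydroxybenzofurans. No stereocentre is formed; C2 and C3 are spectators and the medium is neutral, so neither benzylic ionisation nor ester cleavage has a pathway. The selectivity required is regiochemical (siloxy carbon at C7, meta to the new C5 hydroxyl, not at C6) and is secured by the polarisation of 19 and of the ketene, whose carbonyl ends as the C5–OH. Light near 300 nm addresses the diazo enone chromophore beyond the absorption of the benzyl ethers and the benzoate, and the excess of 19 keeps the ketene from acylating the product phenol.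

Step 13
Reactants: 23 (2R,3R)-2-[3,4-bis(benzyloxy)phenyl]-5-hydroxy-7-[(triisopropylsilyl)oxy]-3,4-dihydro-2H-chromen-3-yl 3-(benzyloxy)-4,5-dimethoxybenzoate
Product: 24 (2R,3R)-2-[3,4-bis(benzyloxy)phenyl]-5,7-dihydroxy-3,4-dihydro-2H-chromen-3-yl 3-(benzyloxy)-4,5-dimethoxybenzoate
Conditions: Bu4NF, AcOH, THF, 0 °C
Reagents that add atoms: none
Why: Fluoride cleaves the aryl silyl ether. Acetic acid buffers the phenoxide so that the C3 ester and the base-sensitive flavan are not exposed to basic fluoride.

Step 14
Reactants: 24 (2R,3R)-2-[3,4-bis(benzyloxy)phenyl]-5,7-dihydroxy-3,4-dihydro-2H-chromen-3-yl 3-(benzyloxy)-4,5-dimethoxybenzoate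
Product: 25 (2R,3R)-2-(3,4-dihydroxyphenyl)-5,7-dihydroxy-3,4-dihydro-2H-chromen-3-yl 3-hydroxy-4,5-dimethoxybenzoate
Conditions: H2 (1 atm), Pd(OH)2/C, THF/MeOH, rt
Reagents that add atoms: none
Why: Hydrogenolysis of the three aryl benzyl ethers under neutral conditions, the standard unmasking of benzylated flavan-3-ol esters. The ester, the methyl ethers and both stereocentres are untouched, and the reaction is stopped at full debenzylation to spare the benzylic O1–C2 bond.

## Compound list

1 | 3-hydroxy-4,5-dimethoxybenzoic acid | COc1cc(C(=O)O)cc(O)c1OC | starting material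
2 | benzyl 3-(benzyloxy)-4,5-dimethoxybenzoate | COc1cc(C(=O)OCc2ccccc2)cc(OCc2ccccc2)c1OC | intermediate
3 | 3-(benzyloxy)-4,5-dimethoxybenzoic acid | COc1cc(C(=O)O)cc(OCc2ccccc2)c1OC | intermediate
4 | furan | c1ccoc1 | starting material
5 | 3,4-bis(benzyloxy)benzaldehyde | O=Cc1ccc(OCc2ccccc2)c(OCc2ccccc2)c1 | starting material
6 | 2-furyllithium | [Li]c1ccco1 | intermediate
7 | rac-[3,4-bis(benzyloxy)phenyl](furan-2-yl)methanol | OC(c1ccco1)c1ccc(OCc2ccccc2)c(OCc2ccccc2)c1 | intermediate
8 | (R)-[3,4-bis(benzyloxy)phenyl](furan-2-yl)methanol | O[C@@H](c1ccco1)c1ccc(OCc2ccccc2)c(OCc2ccccc2)c1 | intermediate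
9 | (2R)-2-[3,4-bis(benzyloxy)phenyl]-6-hydroxy-2H-pyran-3(6H)-one (both C6 epimers) | O=C1C=CC(O)O[C@@H]1c1ccc(OCc2ccccc2)c(OCc2ccccc2)c1 | intermediate
10 | (6R)-6-[3,4-bis(benzyloxy)phenyl]-2H-pyran-2,5(6H)-dione | O=C1C=CC(=O)O[C@@H]1c1ccc(OCc2ccccc2)c(OCc2ccccc2)c1 | intermediate
11 | (5R,6R)-6-[3,4-bis(benzyloxy)phenyl]-5-hydroxy-5,6-dihydro-2H-pyran-2-one | O[C@@H]1C=CC(=O)O[C@@H]1c1ccc(OCc2ccccc2)c(OCc2ccccc2)c1 | intermediate
12 | (2R,3R)-2-[3,4-bis(benzyloxy)phenyl]-6-oxo-3,6-dihydro-2H-pyran-3-yl 3-(benzyloxy)-4,5-dimethoxybenzoate | COc1cc(C(=O)O[C@@H]2C=CC(=O)O[C@@H]2c2ccc(OCc3ccccc3)c(OCc3ccccc3)c2)cc(OCc2ccccc2)c1OC | intermediate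
13 | (2R,3R)-2-[3,4-bis(benzyloxy)phenyl]-6-oxooxan-3-yl 3-(benzyloxy)-4,5-dimethoxybenzoate | COc1cc(C(=O)O[C@@H]2CCC(=O)O[C@@H]2c2ccc(OCc3ccccc3)c(OCc3ccccc3)c2)cc(OCc2ccccc2)c1OC | intermediate
14 | (2R,3R)-2-[3,4-bis(benzyloxy)phenyl]-6-[(diphenoxyphosphoryl)oxy]-3,4-dihydro-2H-pyran-3-yl 3-(benzyloxy)-4,5-dimethoxybenzoate | COc1cc(C(=O)O[C@@H]2CC=C(OP(=O)(Oc3ccccc3)Oc3ccccc3)O[C@@H]2c2ccc(OCc3ccccc3)c(OCc3ccccc3)c2)cc(OCc2ccccc2)c1OC | intermediate
15 | (2R,3R)-2-[3,4-bis(benzyloxy)phenyl]-6-(1-ethoxyethenyl)-3,4-dihydro-2H-pyran-3-yl 3-(benzyloxy)-4,5-dimethoxybenzoate | COc1cc(C(=O)O[C@@H]2CC=C(C(=C)OCC)O[C@@H]2c2ccc(OCc3ccccc3)c(OCc3ccccc3)c2)cc(OCc2ccccc2)c1OC | intermediate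
16 | (2R,3R)-6-acetyl-2-[3,4-bis(benzyloxy)phenyl]-3,4-dihydro-2H-pyran-3-yl 3-(benzyloxy)-4,5-dimethoxybenzoate | COc1cc(C(=O)O[C@@H]2CC=C(C(C)=O)O[C@@H]2c2ccc(OCc3ccccc3)c(OCc3ccccc3)c2)cc(OCc2ccccc2)c1OC | intermediate
17 | (2R,3R)-2-[3,4-bis(benzyloxy)phenyl]-6-(4,4,4-trifluoro-3-oxobutanoyl)-3,4-dihydro-2H-pyran-3-yl 3-(benzyloxy)-4,5-dimethoxybenzoate | COc1cc(C(=O)O[C@@H]2CC=C(C(=O)CC(=O)C(F)(F)F)O[C@@H]2c2ccc(OCc3ccccc3)c(OCc3ccccc3)c2)cc(OCc2ccccc2)c1OC | intermediate
18 | (2R,3R)-2-[3,4-bis(benzyloxy)phenyl]-6-(diazoacetyl)-3,4-dihydro-2H-pyran-3-yl 3-(benzyloxy)-4,5-dimethoxybenzoate | COc1cc(C(=O)O[C@@H]2CC=C(C(=O)C=[N+]=[N-])O[C@@H]2c2ccc(OCc3ccccc3)c(OCc3ccccc3)c2)cc(OCc2ccccc2)c1OC | intermediate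
19 | (triisopropylsilyloxy)acetylene | C#CO[Si](C(C)C)(C(C)C)C(C)C | starting material
20 | (2R,3R)-2-[3,4-bis(benzyloxy)phenyl]-6-(2-oxoethenyl)-3,4-dihydro-2H-pyran-3-yl 3-(benzyloxy)-4,5-dimethoxybenzoate (vinylketene) | COc1cc(C(=O)O[C@@H]2CC=C(C=C=O)O[C@@H]2c2ccc(OCc3ccccc3)c(OCc3ccccc3)c2)cc(OCc2ccccc2)c1OC | intermediate
21 | (2R,3R)-2-[3,4-bis(benzyloxy)phenyl]-6-{4-oxo-2-[(triisopropylsilyl)oxy]cyclobut-2-en-1-yl}-3,4-dihydro-2H-pyran-3-yl 3-(benzyloxy)-4,5-dimethoxybenzoate (both epimers at the cyclobutenone carbon) | COc1cc(C(=O)O[C@@H]2CC=C(C3C(=O)C=C3O[Si](C(C)C)(C(C)C)C(C)C)O[C@@H]2c2ccc(OCc3ccccc3)c(OCc3ccccc3)c2)cc(OCc2ccccc2)c1OC | intermediate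
22 | (2R,3R)-2-[3,4-bis(benzyloxy)phenyl]-6-{4-oxo-2-[(triisopropylsilyl)oxy]buta-1,3-dien-1-yl}-3,4-dihydro-2H-pyran-3-yl 3-(benzyloxy)-4,5-dimethoxybenzoate (dienylketene) | COc1cc(C(=O)O[C@@H]2CC=C(C=C(C=C=O)O[Si](C(C)C)(C(C)C)C(C)C)O[C@@H]2c2ccc(OCc3ccccc3)c(OCc3ccccc3)c2)cc(OCc2ccccc2)c1OC | intermediate
23 | (2R,3R)-2-[3,4-bis(benzyloxy)phenyl]-5-hydroxy-7-[(triisopropylsilyl)oxy]-3,4-dihydro-2H-chromen-3-yl 3-(benzyloxy)-4,5-dimethoxybenzoate | COc1cc(C(=O)O[C@@H]2Cc3c(O)cc(O[Si](C(C)C)(C(C)C)C(C)C)cc3O[C@@H]2c2ccc(OCc3ccccc3)c(OCc3ccccc3)c2)cc(OCc2ccccc2)c1OC | intermediate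
24 | (2R,3R)-2-[3,4-bis(benzyloxy)phenyl]-5,7-dihydroxy-3,4-dihydro-2H-chromen-3-yl 3-(benzyloxy)-4,5-dimethoxybenzoate | COc1cc(C(=O)O[C@@H]2Cc3c(O)cc(O)cc3O[C@@H]2c2ccc(OCc3ccccc3)c(OCc3ccccc3)c2)cc(OCc2ccccc2)c1OC | intermediate
25 | (2R,3R)-2-(3,4-dihydroxyphenyl)-5,7-dihydroxy-3,4-dihydro-2H-chromen-3-yl 3-hydroxy-4,5-dimethoxybenzoate | COc1cc(C(=O)O[C@@H]2Cc3c(O)cc(O)cc3O[C@@H]2c2ccc(O)c(O)c2)cc(O)c1OC | target

## Step count and least certain steps

Total step count: 14. Longest linear sequence: 13 steps (steps 2 to 14, from furan 4 and aldehyde 5 to 25). Step 1 makes acid 3 on a side branch that joins at step 7.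

**Step 12 (key step).** Most likely to go wrong is unproductive photochemistry. The five aromatic rings compete for light, and the excited diazo enol ether can decay by paths other than loss of nitrogen and migration. The new phenol can also be acylated by ketene that has not met the alkyne. The fallback makes the ketene in the dark instead of by light in the annulation flask. It sets out from 18: a Wolff rearrangement under Arndt–Eistert conditions (PhCO2Ag, Et3N, THF/H2O) should give the homologous (dihydropyranyl)acetic acid F1. Treatment with 1-chloro-N,N,2-trimethylprop-1-en-1-amine converts it into the acid chloride F2. Slow addition of F2 to Et3N and 19 in toluene at 80 °C regenerates vinylketene 20 by dehydrochlorination, which passes through 21 and 22 and rejoins the route at 23.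

**Step 5.** Most likely to go wrong is enolisation at C6 under the acidic oxidation, which would aromatise the ring towards a 5-hydroxypyran-2-one and erase the stereocentre that becomes C2; oxidative damage to the electron-rich arene is a second risk. The fallback masks the lactol and oxidises it last, so no ene-dione is formed. It sets out from 9:
- Anomeric silylation (t-BuMe2SiCl, imidazole) gives the silyl acetal F3.
- Hydrogenation (H2, RhCl(PPh3)3) gives the saturated ketone F4.
- LiBH(s-Bu)3 at −78 °C reduces it from the face opposite the aryl group to the cis alcohol F5, as in the reduction of 2-arylchroman-3-ones.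
- Steglich esterification with 3 gives the ester F6.
- Buffered fluoride (Bu4NF, AcOH) gives the lactol F7.
- PhI(OAc)2 with catalytic TEMPO oxidises F7 to lactone 13, where the route is rejoined.

**Step 9.** Most likely to go wrong is attack of the lactone enolate on the neighbouring aroyl group (O-to-C acyl transfer) before it is phosphorylated, or loss of the ketene acetal phosphate on isolation. The fallback brings in the ester only after the base-mediated steps. It sets out from 11:
- Silylation (t-BuMe2SiOTf, 2,6-lutidine) gives the silyl ether F8.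
- Hydrogenation as in step 8 gives the saturated lactone F9.
- The conditions of step 9 give the ketene acetal phosphate F10.
- The conditions of step 10 give, through the ethoxyvinyl diene F11, the methyl ketone F12.
- HF·pyridine removes the silyl group to give the hydroxy ketone F13.
- Steglich esterification of F13 with 3 rejoins the route at 16.

**Step 10.** Most likely to go wrong is slow oxidative addition into the C–OP bond, so that the stannane is lost by protodestannylation, or partial hydrolysis of the ring enol ether when the ketone is unmasked. The fallback reverses the polarity of the coupling. It sets out from 14: stannylation with Me3SnSnMe3 (Pd(PPh3)4, LiCl, THF) gives the vinylstannane F14. Acylation of F14 with acetyl chloride under Stille conditions (PdCl2(PPh3)2, toluene) gives 16 directly, with no enol ether hydrolysis.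

**Step 3.** Most likely to go wrong is a low selectivity factor, because the flat aryl substituent differs less from the furan ring than an alkyl group does, and titanium-promoted ionisation of the doubly activated carbinol. The fallback replaces resolution by asymmetric addition. It sets out from 2-furyllithium 6: transmetalation with EtZnCl gives ethyl(furan-2-yl)zinc F15. Catalysed by the enantiomer of 3-exo-morpholinoisoborneol that directs the furyl group to the face giving the (R)-alcohol, F15 adds to aldehyde 5 and gives 8 directly, so that steps 2 and 3 merge and no material is discarded.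

## Further compounds

F1 | step 12 | 2-[(2R,3R)-2-[3,4-bis(benzyloxy)phenyl]-3-{[3-(benzyloxy)-4,5-dimethoxybenzoyl]oxy}-3,4-dihydro-2H-pyran-6-yl]acetic acid | COc1cc(C(=O)O[C@@H]2CC=C(CC(=O)O)O[C@@H]2c2ccc(OCc3ccccc3)c(OCc3ccccc3)c2)cc(OCc2ccccc2)c1OC
F2 | step 12 | (2R,3R)-2-[3,4-bis(benzyloxy)phenyl]-6-(2-chloro-2-oxoethyl)-3,4-dihydro-2H-pyran-3-yl 3-(benzyloxy)-4,5-dimethoxybenzoate | COc1cc(C(=O)O[C@@H]2CC=C(CC(=O)Cl)O[C@@H]2c2ccc(OCc3ccccc3)c(OCc3ccccc3)c2)cc(OCc2ccccc2)c1OC
F3 | step 5 | (2R)-2-[3,4-bis(benzyloxy)phenyl]-6-[(tert-butyldimethylsilyl)oxy]-2H-pyran-3(6H)-one (both C6 epimers) | O=C1C=CC(O[Si](C)(C)C(C)(C)C)O[C@@H]1c1ccc(OCc2ccccc2)c(OCc2ccccc2)c1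
F4 | step 5 | (2R)-2-[3,4-bis(benzyloxy)phenyl]-6-[(tert-butyldimethylsilyl)oxy]oxan-3-one (both C6 epimers) | O=C1CCC(O[Si](C)(C)C(C)(C)C)O[C@@H]1c1ccc(OCc2ccccc2)c(OCc2ccccc2)c1
F5 | step 5 | (2R,3R)-2-[3,4-bis(benzyloxy)phenyl]-6-[(tert-butyldimethylsilyl)oxy]oxan-3-ol (both C6 epimers) | O[C@@H]1CCC(O[Si](C)(C)C(C)(C)C)O[C@@H]1c1ccc(OCc2ccccc2)c(OCc2ccccc2)c1
F6 | step 5 | (2R,3R)-2-[3,4-bis(benzyloxy)phenyl]-6-[(tert-butyldimethylsilyl)oxy]oxan-3-yl 3-(benzyloxy)-4,5-dimethoxybenzoate (both C6 epimers) | COc1cc(C(=O)O[C@@H]2CCC(O[Si](C)(C)C(C)(C)C)O[C@@H]2c2ccc(OCc3ccccc3)c(OCc3ccccc3)c2)cc(OCc2ccccc2)c1OC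
F7 | step 5 | (2R,3R)-2-[3,4-bis(benzyloxy)phenyl]-6-hydroxyoxan-3-yl 3-(benzyloxy)-4,5-dimethoxybenzoate (both C6 epimers) | COc1cc(C(=O)O[C@@H]2CCC(O)O[C@@H]2c2ccc(OCc3ccccc3)c(OCc3ccccc3)c2)cc(OCc2ccccc2)c1OC
F8 | step 9 | (5R,6R)-6-[3,4-bis(benzyloxy)phenyl]-5-[(tert-butyldimethylsilyl)oxy]-5,6-dihydro-2H-pyran-2-one | CC(C)(C)[Si](C)(C)O[C@@H]1C=CC(=O)O[C@@H]1c1ccc(OCc2ccccc2)c(OCc2ccccc2)c1
F9 | step 9 | (5R,6R)-6-[3,4-bis(benzyloxy)phenyl]-5-[(tert-butyldimethylsilyl)oxy]oxan-2-one | CC(C)(C)[Si](C)(C)O[C@@H]1CCC(=O)O[C@@H]1c1ccc(OCc2ccccc2)c(OCc2ccccc2)c1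
F10 | step 9 | (2R,3R)-2-[3,4-bis(benzyloxy)phenyl]-3-[(tert-butyldimethylsilyl)oxy]-3,4-dihydro-2H-pyran-6-yl diphenyl phosphate | CC(C)(C)[Si](C)(C)O[C@@H]1CC=C(OP(=O)(Oc2ccccc2)Oc2ccccc2)O[C@@H]1c1ccc(OCc2ccccc2)c(OCc2ccccc2)c1
F11 | step 9 | {[(2R,3R)-2-[3,4-bis(benzyloxy)phenyl]-6-(1-ethoxyethenyl)-3,4-dihydro-2H-pyran-3-yl]oxy}(tert-butyl)dimethylsilane | CC(C)(C)[Si](C)(C)O[C@@H]1CC=C(C(=C)OCC)O[C@@H]1c1ccc(OCc2ccccc2)c(OCc2ccccc2)c1
F12 | step 9 | 1-[(2R,3R)-2-[3,4-bis(benzyloxy)phenyl]-3-[(tert-butyldimethylsilyl)oxy]-3,4-dihydro-2H-pyran-6-yl]ethan-1-one | CC(C)(C)[Si](C)(C)O[C@@H]1CC=C(C(C)=O)O[C@@H]1c1ccc(OCc2ccccc2)c(OCc2ccccc2)c1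
F13 | step 9 | 1-[(2R,3R)-2-[3,4-bis(benzyloxy)phenyl]-3-hydroxy-3,4-dihydro-2H-pyran-6-yl]ethan-1-one | O[C@@H]1CC=C(C(C)=O)O[C@@H]1c1ccc(OCc2ccccc2)c(OCc2ccccc2)c1
F14 | step 10 | (2R,3R)-2-[3,4-bis(benzyloxy)phenyl]-6-(trimethylstannyl)-3,4-dihydro-2H-pyran-3-yl 3-(benzyloxy)-4,5-dimethoxybenzoate | COc1cc(C(=O)O[C@@H]2CC=C([Sn](C)(C)C)O[C@@H]2c2ccc(OCc3ccccc3)c(OCc3ccccc3)c2)cc(OCc2ccccc2)c1OC
F15 | step 3 | ethyl(furan-2-yl)zinc | CC[Zn]c1ccco1
A1 | alternative 1 | (2R,3R)-5,7-bis(benzyloxy)-2-[3,4-bis(benzyloxy)phenyl]-3,4-dihydro-2H-chromen-3-ol (5,7,3',4'-tetra-O-benzyl-(−)-epicatechin) | O[C@@H]1Cc2c(OCc3ccccc3)cc(OCc3ccccc3)cc2O[C@@H]1c1ccc(OCc2ccccc2)c(OCc2ccccc2)c1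
A2 | alternative 2 | {[(2R,3R)-5,7-bis(benzyloxy)-2-[3,4-bis(benzyloxy)phenyl]-3,4-dihydro-2H-chromen-3-yl]oxy}(tert-butyl)dimethylsilane | CC(C)(C)[Si](C)(C)O[C@@H]1Cc2c(OCc3ccccc3)cc(OCc3ccccc3)cc2O[C@@H]1c1ccc(OCc2ccccc2)c(OCc2ccccc2)c1
A3 | alternative 3 | (2R,3R)-5,7-bis(benzyloxy)-2-[3,4-bis(benzyloxy)phenyl]-3,4-dihydro-2H-chromen-3-yl 3-(benzyloxy)-4,5-dimethoxybenzoate | COc1cc(C(=O)O[C@@H]2Cc3c(OCc4ccccc4)cc(OCc4ccccc4)cc3O[C@@H]2c2ccc(OCc3ccccc3)c(OCc3ccccc3)c2)cc(OCc2ccccc2)c1OC
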